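Substrate that has gone in and is no longer substrate must stand somewhere else, so the substrate consumed by any time is the fraction fed minus the substrate read.

| flask | substrate | coupling partner | remark | time |
|---|---|---|---|---|
| birch | 0.17 M (fed, over 12 h) | 1.2 equiv | run made earlier; the fed solution adds 0.20 times the starting volume |  |
| maple | 0.38 M (fed, over 12 h) | 1.2 equiv | run made earlier; the fed solution adds 0.20 times the starting volume |  |
| ash | 0.25 M (fed, over 12 h) | 2.4 equiv | run made earlier; the fed solution adds 0.20 times the starting volume |  |
| flask | 0.25 M (fed, over 12 h) | 1.20 equiv | the fed solution adds 0.20 times the starting volume | 25 h |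

| run | time / h | side product B / % | target / % | substrate / % | side product A / % | intermediate A / % | intermediate B / % |
|---|---|---|---|---|---|---|---|
| birch | 1.33 | 0 | 0 | 10.0 | 0.7 | 0.1 | 1.5 |
| birch | 2.00 | 0 | 0.5 | 14.1 | 0 | 3.0 | 0 |
| birch | 3.00 | 2.0 | 0 | 19.6 | 1.3 | 6.0 | 0 |
| birch | 5.00 | 0 | 1.9 | 29.6 | 2.9 | 10.0 | 0 |
| birch | 10.0 | 0.3 | 7.0 | 41.8 | 2.2 | 30.7 | 4.3 |
| birch | 15.0 | 1.3 | 10.8 | 27.7 | 5.6 | 48.3 | 7.2 |
| maple | 1.33 | 0 | 0 | 7.9 | 0.4 | 1.2 | 0.4 |
| maple | 2.00 | 0 | 0.4 | 15.0 | 0.5 | 1.8 | 0 |
| maple | 3.00 | 0 | 0.3 | 20.3 | 0.7 | 2.7 | 2.0 |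
| maple | 5.00 | 0.2 | 2.2 | 29.0 | 0 | 9.8 | 2.3 |
| maple | 10.0 | 1.8 | 5.8 | 39.8 | 0.2 | 27.0 | 6.2 |
| maple | 15.0 | 7.0 | 11.0 | 27.1 | 3.1 | 39.7 | 11.0 |
| ash | 1.33 | 0 | 0 | 9.5 | 0.7 | 1.7 | 1.4 |
| ash | 2.50 | 0 | 0 | 18.2 | 0 | 1.5 | 0.4 |
| ash | 4.00 | 0.3 | 1.2 | 24.9 | 1.5 | 3.8 | 1.4 |
| ash | 8.00 | 0 | 4.6 | 39.5 | 0.9 | 17.9 | 5.0 |
| ash | 15.0 | 5.4 | 11.4 | 27.4 | 3.5 | 37.0 | 13.9 |

(standard deviation of a reading: 1 percentage point)

- percentages count the substrate that a species holds: one side product B counts as two
- every charge counts on the volume at the start, and the solution that is fed holds the whole dose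
- percentages count the whole charge, also what has not yet gone in

* the largest share of what was charged as substrate, at 25 h belongs to (side product A / target / side product B / intermediate A / intermediate B / substrate)
* the largest share itself, whichever of these holds it, in percent of the substrate charged

The target share, target found over substrate consumed, reads 15.0% over birch and maple at 10.0 h. Over birch, maple and ash it reads 15.2% at 15.0 h, so target keeps step with consumption.

Birch, with its feed counted, loses substrate at 0.177 /h. Carried on from the ash reading, that leaves 4.66% in the flask at 25 h. The target share then gives 14.5% of target, and 80.8% remains for intermediate A and whatever follows it.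

In birch and maple, whose charges lie on either side of the flask's, the part of that remainder no longer intermediate A grows from 20.2% to 28.7%. A straight line onward leaves 43.8% as intermediate A, more than the 37.0% beside it. That line is the weak link. Holding the part at its later reading gives 57.6%, so this reckoning commits to the midpoint, 50.7%.

The forecast differs: intermediate A at 32%, with “target about 26%”.

The flask gives intermediate A at 47.7%, with target at 14.7% and substrate at 5.05%.

    intermediate A → decomposed reagent (k = 0.00120 /h)
    substrate → target (k = 0.0250 /h)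
    substrate + intermediate B → side product B (k = 0.520 /M/h)
    intermediate A → side product A (k = 0.0110 /h)
    substrate → intermediate A (k = 0.130 /h)
    coupling partner + intermediate A ⇌ intermediate B (K = 2.00 /M, k = 0.220 /M/h)

At 25.0 h substrate goes into intermediate A 5.2 times as fast as into target, the selectivity factor it also has at 10.7 h, which gives target 16.1% of what these two routes together carry. The target share times the substrate consumed gives 14.4% in the flask, against 14.7% found. In the neighbour charged with 0.10 M of substrate, with 5.83% of substrate left at 25.0 h, the same share gives 14.3%, and that neighbour holds 15.1% of target.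

The numbers in the tables come from a simulation from invented constants; the scatter is artificial.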